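**Plan**
Retrosynthesis: the lower C4–OH is traced back to a C4 ketone, reduced last after the benzyl ethers are removed. The lower ring C is then cut at C4–C4a and O1–C2 into aryl bromide 17 and epoxy amide 9. The interflavanyl C4–C6 bond is cut into 4-methoxyflavan-3-ol 16 and bromophenol 5, and 16 is itself made from 5 and 9 by the same ring-forming operation.
Forward order: ring A block 5 (steps 1–3) and ring B/C3 block 9 (steps 4–5); upper ring C (step 6); C3 inversion and C4 activation (steps 7–8); interflavanyl bond (step 9); lower ring C, the last ring (step 10); debenzylation and ketone reduction (steps 11–12).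
Enabling feature: on ring A of the lower unit the phenol oxygen O1 and its ortho carbon C4a (C–Br, then C–Li) form a 1,3-O,C-dinucleophile that meets the acyl carbon and the benzylic epoxide carbon of 9. The para-oxygen of ring B directs epoxide opening to C2, so the six-membered ring forms.
Stereochemistry: C2/C3 of both units come from the catalyst-controlled epoxidation of step 5 (C3 retained, C2 by inversion, 2,3-trans). The upper C3 is inverted through a 3,4-epoxide (2,3-cis). The upper C4 is set anti to both neighbours in the Friedel–Crafts step (4β). The lower C4 is set by substrate-controlled hydride delivery (3,4-trans).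

Key step: step 10

Remark: the sense of induction in step 5 is assigned by analogy with enone epoxidation and would be confirmed on 9 (the other BINOL enantiomer is used if it is opposite). The descriptor at the upper C4 changes between R and S along the route only through CIP priorities; the geometry (4β) is the same throughout.

**Route**

Step 1
Reactants: 1 2,3-dihydroxybenzaldehyde
Product: 2 2,3-bis(benzyloxy)benzaldehyde
Conditions: BnBr (2.3 equiv), K2CO3, DMF, 60 °C
Reagents that add atoms: benzyl bromide, BrCc1ccccc1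
Why: Williamson etherification of both phenolic hydroxyls with benzyl bromide under carbonate conditions is routine and leaves the aldehyde untouched.

Step 2
Reactants: 2 2,3-bis(benzyloxy)benzaldehyde
Product: 4 2,3-bis(benzyloxy)phenol, via aryl formate 3 (not isolated)
Conditions: mCPBA, CH2Cl2, rt; then K2CO3 (cat.), MeOH, rt
Reagents that add atoms: 3-chloroperbenzoic acid (mCPBA), OOC(=O)c1cccc(Cl)c1
Why: Baeyer–Villiger (Dakin-type) oxidation, in which the electron-rich 2,3-dialkoxyaryl group migrates to oxygen in the Criegee intermediate, should give aryl formate 3, which is cleaved by base-catalysed methanolysis.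

Step 3
Reactants: 4 2,3-bis(benzyloxy)phenol
Product: 5 2,3-bis(benzyloxy)-6-bromophenol
Conditions: NBS (1.0 equiv), i-Pr2NH (10 mol %), CH2Cl2, −20 → 0 °C
Reagents that add atoms: N-bromosuccinimide, O=C1CCC(=O)N1Br
Why: Amine-catalysed electrophilic aromatic bromination with NBS, in which the hydrogen-bonded N-bromoamine delivers bromine next to the hydroxyl, should mark C6 (the only free ortho position) rather than the para position and so fixes where both later bonds to ring A are made.

Step 4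
Reactants: 6 1-(benzyloxy)-4-iodobenzene; 7 4-acryloylmorpholine
Product: 8 (2E)-3-[4-(benzyloxy)phenyl]-1-(morpholin-4-yl)prop-2-en-1-one
Conditions: Pd(OAc)2 (2 mol %), P(o-tol)3 (4 mol %), Et3N, DMF, 100 °C
Reagents that add atoms: none
Why: Mizoroki–Heck arylation of the acrylamide proceeds by syn carbopalladation and syn β-hydride elimination and should give the E-cinnamamide only.

Step 5
Reactants: 8 (2E)-3-[4-(benzyloxy)phenyl]-1-(morpholin-4-yl)prop-2-en-1-one
Product: 9 [(2R,3S)-3-[4-(benzyloxy)phenyl]oxiran-2-yl](morpholin-4-yl)methanone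
Conditions: Sm(O-i-Pr)3/(S)-BINOL/Ph3As=O (1:1:1, 10 mol %), TBHP (decane), 4 Å MS, THF, rt
Reagents that add atoms: tert-butyl hydroperoxide, CC(C)(C)OO
Why: Lanthanide–BINOL–Ph3As=O-catalysed nucleophilic epoxidation of an α,β-unsaturated amide (asymmetric Weitz–Scheffer-type epoxidation), in which the chiral metal peroxide adds to the β-carbon of the amide bound to the same metal, should give the trans-(2R,3S)-epoxide with both centres set by the catalyst.

Step 6
Reactants: 5 2,3-bis(benzyloxy)-6-bromophenol; 9 [(2R,3S)-3-[4-(benzyloxy)phenyl]oxiran-2-yl](morpholin-4-yl)methanone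
Product: 12 (2R,3R)-7,8-bis(benzyloxy)-2-[4-(benzyloxy)phenyl]-3-hydroxychroman-4-one, via dilithiated phenoxide 10 (not isolated), via epoxy ketone 11 (not isolated)
Conditions: t-BuLi (3.1 equiv), THF, −78 °C; 9, −78 → −30 °C; then 2 M HCl, THF, 0 °C → rt
Reagents that add atoms: none
Why: Bromine–lithium exchange on the phenoxide, acylation of aryllithium 10 by the morpholine amide and acid-promoted 6-endo-tet opening of the resulting 2'-hydroxy epoxy ketone 11 at its benzylic carbon (chalcone-epoxide to dihydroflavonol cyclisation) should give the 2,3-trans ketol, C3 being the retained C2 of 9 and C2 arising by inversion.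

Step 7
Reactants: 12 (2R,3R)-7,8-bis(benzyloxy)-2-[4-(benzyloxy)phenyl]-3-hydroxychroman-4-one
Product: 13 (2R,3R)-7,8-bis(benzyloxy)-2-[4-(benzyloxy)phenyl]-4-oxochroman-3-yl methanesulfonate
Conditions: MsCl, Et3N, CH2Cl2, −20 → 0 °C
Reagents that add atoms: methanesulfonyl chloride, CS(Cl)(=O)=O
Why: O-Mesylation of the only hydroxyl at low temperature turns the 3-oxygen into a leaving group without touching C2 or C3, the equatorial mesylate having no antiperiplanar hydrogen for elimination.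

Step 8
Reactants: 13 (2R,3R)-7,8-bis(benzyloxy)-2-[4-(benzyloxy)phenyl]-4-oxochroman-3-yl methanesulfonate
Product: 16 (2R,3R,4S)-7,8-bis(benzyloxy)-2-[4-(benzyloxy)phenyl]-4-methoxychroman-3-ol, via trans-hydroxy mesylate 14 (not isolated), via cis-epoxide 15 (not isolated)
Conditions: NaBH4, THF/MeOH, −20 °C; NaOMe (1.0 equiv), 0 °C → rt; then PPTS (cat.), MeOH, rt
Reagents that add atoms: methanol, CO
Why: NaBH4 should reduce the C4 ketone by axial attack (as in dihydroflavonol reductions) to the 4α-alkoxide trans to the 3β-mesylate, which closes by intramolecular SN2 (epoxide formation from an α-sulfonyloxy alcohol) with inversion at C3 to the 3α,4α-epoxide, and acid-catalysed methanolysis at the benzylic C4 (para to the 7-oxygen) then gives the 4β-methyl ether trans to the now 3α-hydroxyl, so that the unit ends 2,3-cis.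

Step 9
Reactants: 16 (2R,3R,4S)-7,8-bis(benzyloxy)-2-[4-(benzyloxy)phenyl]-4-methoxychroman-3-ol; 5 2,3-bis(benzyloxy)-6-bromophenol (4 equiv, excess recovered)
Product: 17 (2R,3R,4R)-7,8-bis(benzyloxy)-4-[2,3-bis(benzyloxy)-5-bromo-4-hydroxyphenyl]-2-[4-(benzyloxy)phenyl]chroman-3-ol
Conditions: TMSOTf (0.2 equiv), CH2Cl2, −78 → −40 °C
Reagents that add atoms: none
Why: Lewis-acid-mediated Friedel–Crafts benzylation through the flavan-4-yl cation (the proanthocyanidin-type condensation) should join C4 to the position para to the free hydroxyl of 5, the only strongly activated site once the ortho position carries bromine, and the arene should enter anti to the cis-disposed 2-aryl and 3-hydroxyl groups to set 4β.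

Step 10
Reactants: 17 (2R,3R,4R)-7,8-bis(benzyloxy)-4-[2,3-bis(benzyloxy)-5-bromo-4-hydroxyphenyl]-2-[4-(benzyloxy)phenyl]chroman-3-ol; 9 [(2R,3S)-3-[4-(benzyloxy)phenyl]oxiran-2-yl](morpholin-4-yl)methanone
Product: 20 (2R,3R)-7,8-bis(benzyloxy)-6-{(2R,3R,4R)-7,8-bis(benzyloxy)-2-[4-(benzyloxy)phenyl]-3-hydroxychroman-4-yl}-2-[4-(benzyloxy)phenyl]-3-hydroxychroman-4-one, via trilithiated species 18 (not isolated), via epoxy ketone 19 (not isolated)
Conditions: t-BuLi (4.1 equiv), THF, −78 °C; 9 (1.2 equiv), −78 → −30 °C; then 2 M HCl, THF, 0 °C → rt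
Reagents that add atoms: none
Why: t-BuLi removes both O–H protons and exchanges the bromine at C4a of ring A, aryllithium 18 adds to the morpholine amide of 9 to give a tetrahedral adduct that collapses on protonation to 2'-hydroxy epoxy ketone 19, and acid then lets the ring A phenol oxygen open the epoxide at its benzylic carbon. The closest known reaction types are aryllithium acylation by a morpholine (Weinreb-type) amide and the chalcone-epoxide to dihydroflavonol cyclisation (the ring-forming stage of Algar–Flynn–Oyamada chemistry), here run in one flask as a formal [3+3] annulation. The pyranone ring closes in the 6-endo-tet mode, preferred over 5-exo-tet attack at the α-carbon because the 4-benzyloxyphenyl group carries the developing positive charge at C2 while the adjacent carbonyl destabilises charge at C3. C3 of the new ring is the untouched C2 of epoxide 9 and C2 is formed with inversion at the benzylic epoxide carbon, which is also the thermodynamically preferred 2,3-trans diequatorial arrangement should partial ionisation occur, so both centres are controlled by the building block and not by the remote upper unit. The step needs acylation at C4a only and no attack of the aryllithium on the epoxide or on benzylic positions: the bromine fixes the site, exchange at −78 °C outruns deprotonation of the benzyl ethers and of the diarylmethine C4–H, and the amide carbonyl is the faster, chelating electrophile.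

Step 11
Reactants: 20 (2R,3R)-7,8-bis(benzyloxy)-6-{(2R,3R,4R)-7,8-bis(benzyloxy)-2-[4-(benzyloxy)phenyl]-3-hydroxychroman-4-yl}-2-[4-(benzyloxy)phenyl]-3-hydroxychroman-4-one
Product: 21 (2R,3R)-3,7,8-trihydroxy-2-(4-hydroxyphenyl)-6-[(2R,3R,4S)-3,7,8-trihydroxy-2-(4-hydroxyphenyl)chroman-4-yl]chroman-4-one
Conditions: H2 (1 atm), Pd(OH)2/C, THF/MeOH, rt
Reagents that add atoms: none
Why: Catalytic hydrogenolysis cleaves the six aryl benzyl ethers, while the hydrogen-bonded aryl ketone, the ring ether C–O bonds and the diarylmethine C–C bond are expected to persist at 1 atm and room temperature.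

Step 12
Reactants: 21 (2R,3R)-3,7,8-trihydroxy-2-(4-hydroxyphenyl)-6-[(2R,3R,4S)-3,7,8-trihydroxy-2-(4-hydroxyphenyl)chroman-4-yl]chroman-4-one
Product: 22 (2R,3S,4R)-2-(4-hydroxyphenyl)-6-[(2R,3R,4S)-3,7,8-trihydroxy-2-(4-hydroxyphenyl)chroman-4-yl]chromane-3,4,7,8-tetrol (target, epioritin-(4β→6)-oritin-4α-ol)
Conditions: NaBH4 (excess), EtOH, 0 °C → rt; pH 6 buffer work-up under argon
Reagents that add atoms: none
Why: NaBH4 reduction of a 2,3-trans-dihydroflavonol should deliver hydride axially, anti to the axial H-3 (Felkin-type torsional control), so that the new 4-hydroxyl is equatorial and trans to the 3-hydroxyl (4α), as known for dihydroflavonol to flavan-3,4-diol reductions.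

**Compound list**
1 | 2,3-dihydroxybenzaldehyde | O=Cc1cccc(O)c1O | starting material
2 | 2,3-bis(benzyloxy)benzaldehyde | O=Cc1cccc(OCc2ccccc2)c1OCc1ccccc1 | intermediate
3 | 2,3-bis(benzyloxy)phenyl formate (not isolated) | O=COc1cccc(OCc2ccccc2)c1OCc1ccccc1 | intermediate
4 | 2,3-bis(benzyloxy)phenol | Oc1cccc(OCc2ccccc2)c1OCc1ccccc1 | intermediate
5 | 2,3-bis(benzyloxy)-6-bromophenol | Oc1c(Br)ccc(OCc2ccccc2)c1OCc1ccccc1 | intermediate
6 | 1-(benzyloxy)-4-iodobenzene | Ic1ccc(OCc2ccccc2)cc1 | starting material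
7 | 4-acryloylmorpholine | C=CC(=O)N1CCOCC1 | starting material
8 | (2E)-3-[4-(benzyloxy)phenyl]-1-(morpholin-4-yl)prop-2-en-1-one | O=C(/C=C/c1ccc(OCc2ccccc2)cc1)N1CCOCC1 | intermediate
9 | [(2R,3S)-3-[4-(benzyloxy)phenyl]oxiran-2-yl](morpholin-4-yl)methanone (trans-epoxy amide) | O=C(N1CCOCC1)[C@@H]1O[C@H]1c1ccc(OCc2ccccc2)cc1 | intermediate
10 | lithium 2,3-bis(benzyloxy)-6-lithiophenoxide (not isolated) | [Li]Oc1c([Li])ccc(OCc2ccccc2)c1OCc1ccccc1 | intermediate
11 | [3,4-bis(benzyloxy)-2-hydroxyphenyl][(2R,3S)-3-[4-(benzyloxy)phenyl]oxiran-2-yl]methanone (not isolated) | O=C(c1ccc(OCc2ccccc2)c(OCc2ccccc2)c1O)[C@@H]1O[C@H]1c1ccc(OCc2ccccc2)cc1 | intermediate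
12 | (2R,3R)-7,8-bis(benzyloxy)-2-[4-(benzyloxy)phenyl]-3-hydroxychroman-4-one (2,3-trans) | O=C1c2ccc(OCc3ccccc3)c(OCc3ccccc3)c2O[C@H](c2ccc(OCc3ccccc3)cc2)[C@H]1O | intermediate
13 | (2R,3R)-7,8-bis(benzyloxy)-2-[4-(benzyloxy)phenyl]-4-oxochroman-3-yl methanesulfonate | O=C1c2ccc(OCc3ccccc3)c(OCc3ccccc3)c2O[C@H](c2ccc(OCc3ccccc3)cc2)[C@H]1OS(C)(=O)=O | intermediate
14 | (2R,3S,4R)-7,8-bis(benzyloxy)-2-[4-(benzyloxy)phenyl]-4-hydroxychroman-3-yl methanesulfonate (2,3-trans-3,4-trans, formed as its sodium alkoxide, not isolated) | O[C@@H]1c2ccc(OCc3ccccc3)c(OCc3ccccc3)c2O[C@H](c2ccc(OCc3ccccc3)cc2)[C@H]1OS(C)(=O)=O | intermediate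
15 | (1aR,2R,7bR)-4,5-bis(benzyloxy)-2-[4-(benzyloxy)phenyl]-1a,7b-dihydro-2H-oxireno[2,3-c]chromene (3,4-epoxyflavan with the oxirane cis to the 2-aryl group, not isolated) | O1[C@@H]2c3ccc(OCc4ccccc4)c(OCc4ccccc4)c3O[C@H](c3ccc(OCc4ccccc4)cc3)[C@H]12 | intermediate
16 | (2R,3R,4S)-7,8-bis(benzyloxy)-2-[4-(benzyloxy)phenyl]-4-methoxychroman-3-ol (2,3-cis-3,4-trans, 4β-methoxy) | CO[C@H]1c2ccc(OCc3ccccc3)c(OCc3ccccc3)c2O[C@H](c2ccc(OCc3ccccc3)cc2)[C@@H]1O | intermediate
17 | (2R,3R,4R)-7,8-bis(benzyloxy)-4-[2,3-bis(benzyloxy)-5-bromo-4-hydroxyphenyl]-2-[4-(benzyloxy)phenyl]chroman-3-ol (2,3-cis-3,4-trans, 4β-aryl) | c1ccccc1COc1ccc([C@H]2Oc3c(ccc(OCc4ccccc4)c3OCc3ccccc3)[C@H](c3cc(Br)c(O)c(OCc4ccccc4)c3OCc3ccccc3)[C@H]2O)cc1 | intermediate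
18 | trilithiated 17 (3-O-lithium alkoxide, lithium phenoxide, aryl-lithium in place of bromine; not isolated) | c1ccccc1COc1ccc([C@H]2Oc3c(ccc(OCc4ccccc4)c3OCc3ccccc3)[C@H](c3cc([Li])c(O[Li])c(OCc4ccccc4)c3OCc3ccccc3)[C@H]2O[Li])cc1 | intermediate
19 | {3,4-bis(benzyloxy)-5-[(2R,3R,4R)-7,8-bis(benzyloxy)-2-[4-(benzyloxy)phenyl]-3-hydroxychroman-4-yl]-2-hydroxyphenyl}[(2R,3S)-3-[4-(benzyloxy)phenyl]oxiran-2-yl]methanone (not isolated) | c1ccccc1COc1ccc([C@H]2Oc3c(ccc(OCc4ccccc4)c3OCc3ccccc3)[C@H](c3cc(C(=O)[C@@H]5O[C@H]5c5ccc(OCc6ccccc6)cc5)c(O)c(OCc4ccccc4)c3OCc3ccccc3)[C@H]2O)cc1 | intermediate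
20 | (2R,3R)-7,8-bis(benzyloxy)-6-{(2R,3R,4R)-7,8-bis(benzyloxy)-2-[4-(benzyloxy)phenyl]-3-hydroxychroman-4-yl}-2-[4-(benzyloxy)phenyl]-3-hydroxychroman-4-one | c1ccccc1COc1ccc([C@H]2Oc3c(ccc(OCc4ccccc4)c3OCc3ccccc3)[C@H](c3cc4c(c(OCc5ccccc5)c3OCc3ccccc3)O[C@H](c3ccc(OCc5ccccc5)cc3)[C@@H](O)C4=O)[C@H]2O)cc1 | intermediate
21 | (2R,3R)-3,7,8-trihydroxy-2-(4-hydroxyphenyl)-6-[(2R,3R,4S)-3,7,8-trihydroxy-2-(4-hydroxyphenyl)chroman-4-yl]chroman-4-one | Oc1ccc([C@H]2Oc3c(ccc(O)c3O)[C@H](c3cc4c(c(O)c3O)O[C@H](c3ccc(O)cc3)[C@@H](O)C4=O)[C@H]2O)cc1 | intermediate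
22 | (2R,3S,4R)-2-(4-hydroxyphenyl)-6-[(2R,3R,4S)-3,7,8-trihydroxy-2-(4-hydroxyphenyl)chroman-4-yl]chromane-3,4,7,8-tetrol | Oc1ccc([C@H]2Oc3c(ccc(O)c3O)[C@H](c3cc4c(c(O)c3O)O[C@H](c3ccc(O)cc3)[C@@H](O)[C@@H]4O)[C@H]2O)cc1 | target

**Totals**
Total step count: 12.
Longest linear sequence: 10 steps (1, 2, 3, 6, 7, 8, 9, 10, 11, 12). Steps 4 and 5 form the side branch that supplies 9 for steps 6 and 10.

**Steps most likely to fail, with fallbacks**

Step 10. What may go wrong: incomplete bromine–lithium exchange or proton return within the trilithiated species, and aroyl migration or 5-exo opening during the acid stage. The fallback sets out from 17 and returns at 20, and builds the ring by the classical chalcone route without organolithium chemistry. Selective O-alkylation of the phenol of 17 (MOMCl, i-Pr2NEt, CH2Cl2) should give the methoxymethyl ether F1. Palladium-catalysed carbonylative Heck coupling of F1 with 4-(benzyloxy)styrene under CO (Pd(OAc)2, di(1-adamantyl)-n-butylphosphine, Et3N, dioxane, 100 °C) should give the 2'-(methoxymethoxy)chalcone F2. Juliá–Colonna epoxidation (poly-L-leucine, urea–H2O2, DBU, THF) should give the (αR,βS)-epoxychalcone F3. HCl in MeOH/THF then removes the acetal, and the freed phenol closes the ring at the benzylic epoxide carbon to give 20.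

Step 8. What may go wrong: elimination towards the flavone or epimerisation at C3 of the α-sulfonyloxy ketone, or failure to reach the trans-diaxial geometry needed for epoxide closure. The fallback sets out from 12 and returns at 16, and inverts C3 by oxidation and reduction. NaBH4 (THF/EtOH, 0 °C) should give the 2,3-trans-3,4-trans-flavan-3,4-diol F4. Ionic hydrogenation (Et3SiH, TFA, CH2Cl2, 0 °C) should remove the benzylic 4-hydroxyl to give the 2,3-trans-flavan-3-ol F5. Dess–Martin oxidation should give the flavan-3-one F6. LiBH(s-Bu)3 (THF, −78 °C) should attack anti to the 2-aryl group to give the 2,3-cis-flavan-3-ol F7. DDQ in CH2Cl2/MeOH then oxidises C4 of the more electron-rich ring A, and methanol adds trans to the 3-hydroxyl to return 16.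

Step 9. What may go wrong: self-condensation of the electrophile through its own ring A, or loss of regiocontrol on 5. The fallback sets out from 16 and returns at 17, and replaces acid ionisation of an oxygen leaving group by thiophilic activation of a sulfide. Exchange of the 4-methoxy group (BnSH, BF3·OEt2, CH2Cl2, −20 °C) should give the 4β-benzylsulfanyl flavan-3-ol F8. AgBF4 in THF at 0 °C with excess 5 should then form the same C4–aryl bond under essentially neutral conditions to give 17.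

**Further compounds**
F1 | step 10 | (2R,3R,4R)-7,8-bis(benzyloxy)-4-[2,3-bis(benzyloxy)-5-bromo-4-(methoxymethoxy)phenyl]-2-[4-(benzyloxy)phenyl]chroman-3-ol | c1ccccc1COc1ccc([C@H]2Oc3c(ccc(OCc4ccccc4)c3OCc3ccccc3)[C@H](c3cc(Br)c(OCOC)c(OCc4ccccc4)c3OCc3ccccc3)[C@H]2O)cc1
F2 | step 10 | (2E)-1-{3,4-bis(benzyloxy)-5-[(2R,3R,4R)-7,8-bis(benzyloxy)-2-[4-(benzyloxy)phenyl]-3-hydroxychroman-4-yl]-2-(methoxymethoxy)phenyl}-3-[4-(benzyloxy)phenyl]prop-2-en-1-one | c1ccccc1COc1ccc([C@H]2Oc3c(ccc(OCc4ccccc4)c3OCc3ccccc3)[C@H](c3cc(C(=O)/C=C/c5ccc(OCc6ccccc6)cc5)c(OCOC)c(OCc4ccccc4)c3OCc3ccccc3)[C@H]2O)cc1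
F3 | step 10 | {3,4-bis(benzyloxy)-5-[(2R,3R,4R)-7,8-bis(benzyloxy)-2-[4-(benzyloxy)phenyl]-3-hydroxychroman-4-yl]-2-(methoxymethoxy)phenyl}[(2R,3S)-3-[4-(benzyloxy)phenyl]oxiran-2-yl]methanone | c1ccccc1COc1ccc([C@H]2Oc3c(ccc(OCc4ccccc4)c3OCc3ccccc3)[C@H](c3cc(C(=O)[C@@H]5O[C@H]5c5ccc(OCc6ccccc6)cc5)c(OCOC)c(OCc4ccccc4)c3OCc3ccccc3)[C@H]2O)cc1
F4 | step 8 | (2R,3S,4R)-7,8-bis(benzyloxy)-2-[4-(benzyloxy)phenyl]chromane-3,4-diol | O[C@@H]1c2ccc(OCc3ccccc3)c(OCc3ccccc3)c2O[C@H](c2ccc(OCc3ccccc3)cc2)[C@H]1O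
F5 | step 8 | (2R,3S)-7,8-bis(benzyloxy)-2-[4-(benzyloxy)phenyl]chroman-3-ol | C1c2ccc(OCc3ccccc3)c(OCc3ccccc3)c2O[C@H](c2ccc(OCc3ccccc3)cc2)[C@H]1O
F6 | step 8 | (2R)-7,8-bis(benzyloxy)-2-[4-(benzyloxy)phenyl]chroman-3-one | O=C1Cc2ccc(OCc3ccccc3)c(OCc3ccccc3)c2O[C@@H]1c1ccc(OCc2ccccc2)cc1
F7 | step 8 | (2R,3R)-7,8-bis(benzyloxy)-2-[4-(benzyloxy)phenyl]chroman-3-ol | C1c2ccc(OCc3ccccc3)c(OCc3ccccc3)c2O[C@H](c2ccc(OCc3ccccc3)cc2)[C@@H]1O
F8 | step 9 | (2R,3S,4S)-7,8-bis(benzyloxy)-2-[4-(benzyloxy)phenyl]-4-(benzylsulfanyl)chroman-3-ol | c1ccccc1CS[C@H]1c2ccc(OCc3ccccc3)c(OCc3ccccc3)c2O[C@H](c2ccc(OCc3ccccc3)cc2)[C@@H]1O
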